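A direct plan would make a bis-silylated hispidin from catechol (bromination, silylation, Heck coupling with methyl vinyl ketone to enone A2, malonyl dichloride pyranone annulation), chlorinate it at C3 to A1, and build the dihydrofuran on this pyranone by a diamine-catalysed Michael addition/3-exo-tet closure of A1 with A2 followed by acid-induced cyclopropane-to-dihydrofuran expansion to methyl ketone A3. A second malonyl dichloride annulation on A3 and desilylation would finish. Its weakest steps would be:
(a) the run-up, where four linear steps, one of them a low-yielding annulation, would only rebuild a 6-styryl-4-hydroxy-2-pyranone whose ring is sold as triacetic acid lactone;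
(b) the cascade to A3, which would rest both stereocentres and the ring fusion on untested events at once (iminium face selectivity with a 3-chloropyranolate, choice of the cyclopropane bond that breaks, O4 versus O2 reclosure) and would pass C2 through a benzylic cation, so that its configuration would depend on equilibration alone;
(c) the pyranone annulation on A3, which would expose the most advanced intermediate, whose C3–H is acidic and β to a pyranolate leaving group, to amide base and malonyl dichloride, inviting epimerisation and E1cB ring opening.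

**Plan of the new route.** The dihydrofuran is cut at O1–C7a and C2–C3, so that C2 and O1 leave together as the C=O group of protected protocatechualdehyde (a [4+1] annulation). The C3a–C3 bond is then cut to a 4-hydroxy-2-pyranone and a pyranone-6-carbaldehyde (reductive alkylation), and the styryl C=C to the same aldehyde and triacetic acid lactone. Both pyranone rings (ring A, later ring-fused; ring B, pendant) are bought as triacetic acid lactone, and the dihydrofuran is the last ring to form. No pyranone is annulated and no halogenation is needed. The ring oxygen can close only on the sulfonate-bearing C7a, C2 arises in a catalyst-controlled C–C bond formation, and its C–O bond is never ionised. Enabling feature: C3 is a methylene bound to C6 of ring B (a bis-vinylogous α-carbon of that lactone, nucleophilic after O-silylation) and to C3 of ring A, next to the vinylogous acyl carbon C7a that accepts the aldehyde oxygen.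

Key step: step 7

Conventions: Ar = 3,4-bis(tert-butyldimethylsilyloxy)phenyl; core numbering O1, C2, C3, C3a, C4, O5, C6, C7, C7a is also used for the atoms that become these positions.
Assumption: the sense of induction of the bis(phosphoramide)·SiCl4 system with aromatic aldehydes is taken to carry over to nucleophile 11; the catalyst enantiomer that delivers 11 to the Si face of 2 is written as (S,S), and the antipode is used if the sense proves opposite.

Step 1
Reactants: 1 3,4-dihydroxybenzaldehyde
Product: 2 3,4-bis(tert-butyldimethylsilyloxy)benzaldehyde (ArCHO)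
Conditions: TBSCl (2.4 equiv), imidazole (5 equiv), DMF, rt
Reagents that add atoms: tert-butyldimethylsilyl chloride, CC(C)(C)[Si](C)(C)Cl
Why: Imidazole-promoted silylation masks the catechol with groups that tolerate amide bases, SiCl4 and amidines and leave with fluoride.

Step 2
Reactants: 3 4-hydroxy-6-methyl-2H-pyran-2-one (triacetic acid lactone); 2 ArCHO
Product: 5 6-[(E)-2-Ar-ethenyl]-4-hydroxy-2H-pyran-2-one, via aldol adduct 4 (not isolated)
Conditions: LiN(iPr)2 (2.3 equiv), THF–DMPU, −78 °C; 2 (1.0 equiv); AcOH; then pyridinium p-toluenesulfonate (10 mol%), toluene, 80 °C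
Reagents that add atoms: none
Why: The dianion of 3 adds through its C6-methyl carbon to the aldehyde (lateral-metalation aldol), and the electron-rich benzylic alcohol 4 should lose water under mild acid (E1) to the conjugated E-alkene.

Step 3
Reactants: 3 triacetic acid lactone
Product: 6 6-methyl-4-[2-(trimethylsilyl)ethoxy]-2H-pyran-2-one
Conditions: 2-(trimethylsilyl)ethanol (1.2 equiv), PPh3, diisopropyl azodicarboxylate, THF, 0 °C → rt
Reagents that add atoms: 2-(trimethylsilyl)ethanol, OCC[Si](C)(C)C
Why: Mitsunobu O-alkylation of the vinylogous acid is selective for the 4-oxygen and installs an ether that survives oxidation, base and Lewis acid and fragments with fluoride.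

Step 4
Reactants: 6 silylethyl ether of triacetic acid lactone
Product: 7 2-oxo-4-[2-(trimethylsilyl)ethoxy]-2H-pyran-6-carbaldehyde
Conditions: SeO2 (2 equiv), 1,4-dioxane, 150 °C, sealed tube
Reagents that add atoms: selenium dioxide, O=[Se]=O
Why: Riley oxidation of the activated C6 methyl group, known for 4-methoxy-6-methyl-2-pyranone, should stop at the electron-poor aldehyde.

Step 5
Reactants: 5 silylated hispidin; 7 pyranone aldehyde
Product: 9 6-[(E)-2-Ar-ethenyl]-4-hydroxy-3-({2-oxo-4-[2-(trimethylsilyl)ethoxy]-2H-pyran-6-yl}methyl)-2H-pyran-2-one, via alkylidene pyrandione 8 (not isolated)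
Conditions: L-proline (20 mol%), Hantzsch ester (diethyl 2,6-dimethyl-1,4-dihydropyridine-3,5-dicarboxylate, 1.1 equiv), CH2Cl2, rt
Reagents that add atoms: none
Why: In this organocatalytic three-component reductive alkylation, Knoevenagel condensation at C3 of the 4-hydroxypyranone gives the strongly hydride-accepting alkylidene dione 8, which the Hantzsch ester reduces before a second pyranone can add and without touching the styryl group.

Step 6
Reactants: 9 bis(pyranonyl)methane
Product: 10 6-[(E)-2-Ar-ethenyl]-2-oxo-3-({2-oxo-4-[2-(trimethylsilyl)ethoxy]-2H-pyran-6-yl}methyl)-2H-pyran-4-yl 4-methylbenzenesulfonate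
Conditions: TsCl (1.1 equiv), Et3N (1.5 equiv), CH2Cl2, 0 °C
Reagents that add atoms: p-toluenesulfonyl chloride, Cc1ccc(S(=O)(=O)Cl)cc1
Why: O-Sulfonylation of the vinylogous acid turns C4 of ring A (the later C7a) into the carbon of a vinylogous carboxylic–sulfonic anhydride, while Et3N leaves the neutral C3–H acid untouched.

Step 7 (key step)
Reactants: 10 tosylate; 2 ArCHO
Product: 13 (2S,3S)-2-Ar-6-[(E)-2-Ar-ethenyl]-3-{2-oxo-4-[2-(trimethylsilyl)ethoxy]-2H-pyran-6-yl}-2,3-dihydro-4H-furo[3,2-c]pyran-4-one (trans), via silyl trienol ether 11 (not isolated), via open aldol adduct 12 (not isolated)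
Conditions: TBSOTf (1.2 equiv), iPr2NEt (1.5 equiv), CH2Cl2, 0 °C; pentane, filter, concentrate; then 2 (1.3 equiv), SiCl4 (1.5 equiv), (S,S)-bis(phosphoramide) [two cyclic phosphoramide units of N,N′-dimethyl-1,1′-binaphthyl-2,2′-diamine joined by an N,N′-dimethylpentane-1,5-diamine chain] (5 mol%), iPr2NEt (10 mol%), CH2Cl2, −78 → −50 °C; aq. NaHCO3; then DBU (1.5 equiv), THF, 0 °C → rt
Reagents that add atoms: tert-butyldimethylsilyl trifluoromethanesulfonate, CC(C)(C)[Si](C)(C)OS(=O)(=O)C(F)(F)F (its silyl group is carried by 11 only and leaves again)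
Why: Proposed new method: an enantioselective bis-vinylogous Mukaiyama aldol addition coupled to an intramolecular addition–elimination, in sum a [4+1] annulation that inserts the C=O group of 2 as C2–O1 between C3 and C7a. O-Silylation of the lactone carbonyl of ring B and loss of one C3 proton give 11, the anhydrobase of a 2-silyloxypyrylium ion, whose exocyclic carbon C3 attacks the aldehyde held on the chiral [bis(phosphoramide)·SiCl3]+ cation and thereby restores the aromatic pyranone B; the closest known reactions are the Lewis-base-catalysed SiCl4 Mukaiyama aldol additions of silyl dienol and trienol ethers to aromatic aldehydes (attack from the remote carbon, aldehyde face fixed by the catalyst) and the lateral-metalation aldol reactions of 4-alkoxy-6-methyl-2-pyranones. After hydrolysis of the trichlorosilyl ether the C2 hydroxyl of 12 closes the dihydrofuran on C7a of ring A with loss of tosylate, a five-membered addition–elimination (formally 5-endo-trig in the addition event, leaving group exocyclic) of the kind seen in SNAr closures of 2-(2-haloaryl)ethanols to dihydrobenzofurans, so that only the furo[3,2-c] fusion can result. C2 (S) is set by the catalyst through attack on the Si face of the aldehyde and its C–O bond is not broken afterwards; C3 is a vinylogous α-carbon of ring B that epimerises under the amidine base in 12 and should settle trans to the C2 aryl group (S) in the ring. The step needs attack through the exocyclic C3 and not through the ring carbons of ring B, which re-aromatisation secures, and ring closure ahead of E1cB loss of water from 12, which the high electrophilicity of C7a and the poor hydroxide leaving group secure.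

Step 8
Reactants: 13 pentasilylated hypholomine B
Product: 14 hypholomine B
Conditions: Bu4NF (10 equiv), AcOH (10 equiv), THF, 0 °C → rt, argon; size-exclusion gel, MeOH
Reagents that add atoms: none
Why: Fluoride cleaves the four aryl silyl ethers and attacks the trimethylsilyl group of the silylethyl ether, which fragments to ethene and the pyranolate as silylethyl esters do, while the acetic acid buffer keeps the phenols protonated so that neither quinone methide ring opening nor C3 epimerisation should start.

## Compound list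
1 | 3,4-dihydroxybenzaldehyde | O=Cc1ccc(O)c(O)c1 | starting material
2 | 3,4-bis(tert-butyldimethylsilyloxy)benzaldehyde | O=Cc1ccc(O[Si](C)(C)C(C)(C)C)c(O[Si](C)(C)C(C)(C)C)c1 | intermediate
3 | 4-hydroxy-6-methyl-2H-pyran-2-one (triacetic acid lactone) | Cc1cc(O)cc(=O)o1 | starting material
4 | 6-(2-Ar-2-hydroxyethyl)-4-hydroxy-2H-pyran-2-one (racemic) | O=c1cc(O)cc(CC(O)c2ccc(O[Si](C)(C)C(C)(C)C)c(O[Si](C)(C)C(C)(C)C)c2)o1 | intermediate
5 | 6-[(E)-2-Ar-ethenyl]-4-hydroxy-2H-pyran-2-one | O=c1cc(O)cc(/C=C/c2ccc(O[Si](C)(C)C(C)(C)C)c(O[Si](C)(C)C(C)(C)C)c2)o1 | intermediate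
6 | 6-methyl-4-[2-(trimethylsilyl)ethoxy]-2H-pyran-2-one | Cc1cc(OCC[Si](C)(C)C)cc(=O)o1 | intermediate
7 | 2-oxo-4-[2-(trimethylsilyl)ethoxy]-2H-pyran-6-carbaldehyde | O=Cc1cc(OCC[Si](C)(C)C)cc(=O)o1 | intermediate
8 | 6-[(E)-2-Ar-ethenyl]-3-({2-oxo-4-[2-(trimethylsilyl)ethoxy]-2H-pyran-6-yl}methylidene)-2H-pyran-2,4(3H)-dione (alkene geometry at C3 open) | O=C1OC(/C=C/c2ccc(O[Si](C)(C)C(C)(C)C)c(O[Si](C)(C)C(C)(C)C)c2)=CC(=O)C1=Cc1cc(OCC[Si](C)(C)C)cc(=O)o1 | intermediate
9 | 6-[(E)-2-Ar-ethenyl]-4-hydroxy-3-({2-oxo-4-[2-(trimethylsilyl)ethoxy]-2H-pyran-6-yl}methyl)-2H-pyran-2-one | O=c1oc(/C=C/c2ccc(O[Si](C)(C)C(C)(C)C)c(O[Si](C)(C)C(C)(C)C)c2)cc(O)c1Cc1cc(OCC[Si](C)(C)C)cc(=O)o1 | intermediate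
10 | 6-[(E)-2-Ar-ethenyl]-2-oxo-3-({2-oxo-4-[2-(trimethylsilyl)ethoxy]-2H-pyran-6-yl}methyl)-2H-pyran-4-yl 4-methylbenzenesulfonate | O=c1oc(/C=C/c2ccc(O[Si](C)(C)C(C)(C)C)c(O[Si](C)(C)C(C)(C)C)c2)cc(OS(=O)(=O)c2ccc(C)cc2)c1Cc1cc(OCC[Si](C)(C)C)cc(=O)o1 | intermediate
11 | 3-({6-(tert-butyldimethylsilyloxy)-4-[2-(trimethylsilyl)ethoxy]-2H-pyran-2-ylidene}methyl)-6-[(E)-2-Ar-ethenyl]-2-oxo-2H-pyran-4-yl 4-methylbenzenesulfonate (exocyclic alkene geometry open) | O=c1oc(/C=C/c2ccc(O[Si](C)(C)C(C)(C)C)c(O[Si](C)(C)C(C)(C)C)c2)cc(OS(=O)(=O)c2ccc(C)cc2)c1C=C1C=C(OCC[Si](C)(C)C)C=C(O[Si](C)(C)C(C)(C)C)O1 | intermediate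
12 | 3-[(2S)-2-Ar-2-hydroxy-1-{2-oxo-4-[2-(trimethylsilyl)ethoxy]-2H-pyran-6-yl}ethyl]-6-[(E)-2-Ar-ethenyl]-2-oxo-2H-pyran-4-yl 4-methylbenzenesulfonate (epimers at C1 of the ethyl chain) | O=c1oc(/C=C/c2ccc(O[Si](C)(C)C(C)(C)C)c(O[Si](C)(C)C(C)(C)C)c2)cc(OS(=O)(=O)c2ccc(C)cc2)c1C(c1cc(OCC[Si](C)(C)C)cc(=O)o1)[C@H](O)c1ccc(O[Si](C)(C)C(C)(C)C)c(O[Si](C)(C)C(C)(C)C)c1 | intermediate
13 | (2S,3S)-2-Ar-6-[(E)-2-Ar-ethenyl]-3-{2-oxo-4-[2-(trimethylsilyl)ethoxy]-2H-pyran-6-yl}-2,3-dihydro-4H-furo[3,2-c]pyran-4-one (trans) | O=c1cc(OCC[Si](C)(C)C)cc([C@H]2c3c(cc(/C=C/c4ccc(O[Si](C)(C)C(C)(C)C)c(O[Si](C)(C)C(C)(C)C)c4)oc3=O)O[C@@H]2c2ccc(O[Si](C)(C)C(C)(C)C)c(O[Si](C)(C)C(C)(C)C)c2)o1 | intermediate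
14 | hypholomine B, (2S,3S)-2-(3,4-dihydroxyphenyl)-6-[(E)-2-(3,4-dihydroxyphenyl)ethenyl]-3-(4-hydroxy-2-oxo-2H-pyran-6-yl)-2,3-dihydro-4H-furo[3,2-c]pyran-4-one | O=c1cc(O)cc([C@H]2c3c(cc(/C=C/c4ccc(O)c(O)c4)oc3=O)O[C@@H]2c2ccc(O)c(O)c2)o1 | target

Total step count: 8. Longest linear sequence: 6 steps (3 → 6 → 7 → 9 → 10 → 13 → 14; the branch 1 → 2 → 5 → 9 is equally long).

Steps most likely to fail:

Step 7. The hindered, acceptor-substituted trienol ether may react slowly or with poor face selectivity toward the electron-rich aldehyde, and under the amidine base the closed ring may reopen by E1cB, which would erode the enantiomeric purity at C2. The fallback sets out from 10 and makes the same two bonds without silicon by direct lateral metalation: LiN(SiMe3)2 (1.05 equiv), THF, −78 °C, then 2, so that the lithium aldolate closes on C7a as it forms. Each event is known (lateral lithiation–aldol of 4-alkoxy-6-alkyl-2-pyranones, alkoxide displacement at C4 of 4-sulfonyloxy-2-pyranones). This would give the trans compound as the racemate, that is 13 together with its enantiomer ent-13 F1; the two would be separated by preparative chromatography on a chiral stationary phase (amylose tris(3,5-dimethylphenylcarbamate)), and the route is rejoined at 13.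

Step 8. The silylethyl ether may be cleaved incompletely by buffered fluoride, and an unbuffered medium would allow phenoxide-driven ring opening or air oxidation of the catechols. The fallback sets out from 13: Et3N·3HF (THF, 0 °C → rt) would remove only the four aryl silyl ethers to give 4′-O-[2-(trimethylsilyl)ethyl]hypholomine B F2. Its silylethyl ether would then be cleaved by acidolysis instead of fluoride (CF3CO2H–CH2Cl2 1:4, 0 °C, β-silyl fragmentation as for silylethyl esters), which gives 14.

Step 4. At 150 °C the oxidation may run on to the acid or degrade the silylethyl ether. The fallback sets out from 6: radical bromination of the methyl group (N-bromosuccinimide, azobisisobutyronitrile, PhCF3, 80 °C, as known for the 4-methoxy analogue) would give 6-(bromomethyl)-4-[2-(trimethylsilyl)ethoxy]-2H-pyran-2-one F3. Amine N-oxide oxidation of the bromide (N-methylmorpholine N-oxide, MeCN, rt, Kornblum type) would convert it into 7.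

Further compounds
F1 | step 7 | ent-13, (2R,3R)-2-Ar-6-[(E)-2-Ar-ethenyl]-3-{2-oxo-4-[2-(trimethylsilyl)ethoxy]-2H-pyran-6-yl}-2,3-dihydro-4H-furo[3,2-c]pyran-4-one, formed with 13 as the racemate | O=c1cc(OCC[Si](C)(C)C)cc([C@@H]2c3c(cc(/C=C/c4ccc(O[Si](C)(C)C(C)(C)C)c(O[Si](C)(C)C(C)(C)C)c4)oc3=O)O[C@H]2c2ccc(O[Si](C)(C)C(C)(C)C)c(O[Si](C)(C)C(C)(C)C)c2)o1
F2 | step 8 | (2S,3S)-2-(3,4-dihydroxyphenyl)-6-[(E)-2-(3,4-dihydroxyphenyl)ethenyl]-3-{2-oxo-4-[2-(trimethylsilyl)ethoxy]-2H-pyran-6-yl}-2,3-dihydro-4H-furo[3,2-c]pyran-4-one | O=c1cc(OCC[Si](C)(C)C)cc([C@H]2c3c(cc(/C=C/c4ccc(O)c(O)c4)oc3=O)O[C@@H]2c2ccc(O)c(O)c2)o1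
F3 | step 4 | 6-(bromomethyl)-4-[2-(trimethylsilyl)ethoxy]-2H-pyran-2-one | BrCc1cc(OCC[Si](C)(C)C)cc(=O)o1
A1 | direct plan | 3-chloro-6-[(E)-2-Ar-ethenyl]-4-hydroxy-2H-pyran-2-one | O=c1c(Cl)c(O)cc(/C=C/c2ccc(O[Si](C)(C)C(C)(C)C)c(O[Si](C)(C)C(C)(C)C)c2)o1
A2 | direct plan | (E)-4-Ar-but-3-en-2-one | CC(=O)/C=C/c1ccc(O[Si](C)(C)C(C)(C)C)c(O[Si](C)(C)C(C)(C)C)c1
A3 | direct plan | (2S,3S)-3-acetyl-2-Ar-6-[(E)-2-Ar-ethenyl]-2,3-dihydro-4H-furo[3,2-c]pyran-4-one | CC(=O)[C@H]1c2c(cc(/C=C/c3ccc(O[Si](C)(C)C(C)(C)C)c(O[Si](C)(C)C(C)(C)C)c3)oc2=O)O[C@@H]1c1ccc(O[Si](C)(C)C(C)(C)C)c(O[Si](C)(C)C(C)(C)C)c1
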